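Time came first at the meeting: the flask is to be read at 6.0 h, and the question was how many half-lives of X that is.

in all of them: J 5.8 mM (held)

| flask | X | remark | time |
|---|---|---|---|
| eta | 0.029 M | run made earlier |  |
| delta | 0.066 M | run made earlier |  |
| flask | 0.044 M |  | 6.0 h |

| run | time / h | Q / % | X / % |
|---|---|---|---|
| eta | 0.500 | 6.1 | 94.9 |
| eta | 1.00 | 9.7 | 88.8 |
| eta | 1.50 | 14.7 | 83.2 |
| eta | 2.50 | 22.4 | 74.9 |
| eta | 4.00 | 30.5 | 62.6 |
| eta | 8.00 | 38.9 | 40.1 |
| delta | 1.33 | 14.0 | 84.5 |
| delta | 2.50 | 21.8 | 75.4 |
| delta | 4.00 | 29.4 | 65.0 |
| delta | 5.00 | 34.9 | 56.9 |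
| delta | 6.00 | 35.5 | 50.1 |
| delta | 8.00 | 40.8 | 40.7 |

(standard deviation of a reading: 1 percentage point)

* how much Q there is at 6.0 h, in percent of the X charged
* the change that raises the amount of Q at 6.0 h, in percent of the X charged most ("none" if none brings more than 2 percentage points) (ash / alder / none)
* amount of Q at 6.0 h, in percent of the X charged, after ash

- ash: doubling the transfer coefficient of J, all else as stated
- alder: doubling the saturation concentration of J, all else as stated

- at the start none of J is in solution

The first speaker noted that the delta charge is twice the eta charge, yet the last readings of X agree within the scatter, 40.1% against 40.7%. She therefore treated X as pseudo-first-order. From the eta reading she took 6.07 h as the half-life of X, the time for c(X) to halve with J held as stated, at charges between these two. The flask then stands at 0.989 half-lives, which leaves 50.4% of X.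

The second speaker took the cheapest route to Q. The flask's 0.044 M lies between the two charges, so he read Q from the delta run at 6.00 h, the asked time: 35.5%, with 14 percentage points of the charge in neither X nor Q.

The forecast was then entered: 36% of Q, alder as the best change, and 36.3% after ash. On alder it cautioned: “The J order is untested, since J was never varied”.

The flask gives 35.9% of Q, 36.0% after ash.

    J ⇌ L, rate k1*(csat - [L]) (kL = 3.40 min⁻¹)
    X + L → Q (k = 0.330 M⁻¹ min⁻¹)
    L + Q → Z (k = 0.0160 M⁻¹ min⁻¹)
    Q → G (k = 0.00160 min⁻¹)

The best change is alder: it gains 15 points, against 0.04 points for ash. At 1.80 h Q is made 5.43 times faster than it is used up, each step taken net, but at 6.00 h the factor is 1.58. After its 0.989 half-lives, this flask holds 50% of X. The same flask read at 15 h stands at 2.47 half-lives, which leaves 18.0% of X. The computed flask holds 18% of X and 34.1% of Q.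

All runs are simulated from invented constants; scatter was added.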